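**Retrosynthetic overview**

1. Target 36 ⇐ macrocyclic lactone 31: the C7 acetate and the C15=C17 methylene come last (Eschenmoser methylenation, silyl-to-acetyl exchange).
2. 31 ⇐ seco enol triflate 29: the fourteen-membered carbocycle is closed last, at C4–C5, by B-alkyl Suzuki–Miyaura coupling.
3. 29 ⇐ dioxanyl methyl ketone 10 + lactone phosphonium salt 25: C12=C13 by Z-selective Wittig olefination.
4. 10 ⇐ nerol 1: enzymatic allylic hydroxylation, double Sharpless epoxidation, H2O2 opening at C8 then 6-exo peroxide attack at C11 (1,2-dioxane, first ring), glycol cleavage.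
5. 25 ⇐ enal 14 + (Z)-allylboronate 17: catalytic asymmetric syn-allylboration, hydroboration, oxidative lactonisation (cis γ-lactone, second ring).

Locants C1–C20 are the cembrane locants of the target (C16 lactone carbonyl, C17 exocyclic methylene, C18/C19/C20 the methyls on C4/C8/C12). Descriptors given with these locants are the CIP descriptors of the compound named.

Assumption: the target is taken exactly as the SMILES draws it, (1S,2S,3E,7R,8R,11S,12Z), with a cis-fused lactone and a cis-bridged 1,2-dioxane.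

**Route**

Step 1
Reactants: 1 nerol
Product: 2 (2E,6Z)-2,6-dimethylocta-2,6-diene-1,8-diol (8-hydroxynerol)
Conditions: resting E. coli cells co-producing the cytochrome P450 monooxygenase CYP76B6 (geraniol 8-hydroxylase), its NADPH–P450 reductase and a formate dehydrogenase; HCO2Na, air, KH2PO4/K2HPO4 buffer pH 7.5, 28 °C
Reagents that add atoms: dioxygen, O=O
Why: The cytochrome P450 monooxygenase carries out an enzymatic allylic C–H hydroxylation of only the terminal (E)-methyl group, giving an achiral diol in which both trisubstituted alkenes are now allylic alcohols.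

Step 2
Reactants: 2 8-hydroxynerol
Product: 3 bis-epoxy diol (7R,8S,11R,12R)
Conditions: Ti(OiPr)4 (0.3 equiv), D-(−)-diethyl tartrate (0.36 equiv), tBuOOH (4 equiv), 4 Å MS, CH2Cl2, −20 °C
Reagents that add atoms: tert-butyl hydroperoxide, CC(C)(C)OO
Why: Double Sharpless asymmetric epoxidation, in which the titanium–tartrate catalyst delivers oxygen to the same enantioface of each allylic alcohol and so sets C7, C8, C11 and C12 under catalyst control, the second epoxidation raising the enantiomeric purity.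

Step 3
Reactants: 3 bis-epoxy diol
Product: 4 bis-epoxy dipivalate (7R,8S,11R,12R)
Conditions: pivaloyl chloride (2.5 equiv), pyridine, 4-(dimethylamino)pyridine (cat.), CH2Cl2, 0 °C → rt
Reagents that add atoms: pivaloyl chloride, CC(C)(C)C(Cl)=O
Why: Simple acylation that protects both primary alcohols with base-stable, migration-resistant esters and electronically deactivates the neighbouring epoxide carbons C7 and C12 towards acid-promoted opening.

Step 4
Reactants: 4 bis-epoxy dipivalate
Product: 6 dioxane diol dipivalate (7R,8R,11S,12R), via hydroperoxy epoxide 5 (not isolated)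
Conditions: H2O2 (anhydrous, 2 M in Et2O, 5 equiv), H3PMo12O40 (2 mol %), Et2O, 0 °C; aqueous wash; then Cs2CO3, MeCN, 0 °C → rt
Reagents that add atoms: hydrogen peroxide, OO
Why: Acid-catalysed perhydrolysis opens the 7,8-epoxide at the tertiary carbon C8 with inversion, and the derived peroxide anion then opens the 11,12-epoxide by 6-exo-tet SN2 attack at C11 with inversion, so C8 and C11 are set stereospecifically and C7 and C12 end up cis on the 1,2-dioxane.

Step 5
Reactants: 6 dioxane diol dipivalate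
Product: 7 C7 tert-butyldimethylsilyl ether
Conditions: TBSOTf (1.1 equiv), 2,6-lutidine, CH2Cl2, −78 °C
Reagents that add atoms: tert-butyldimethylsilyl trifluoromethanesulfonate, CC(C)(C)[Si](C)(C)OS(=O)(=O)C(F)(F)F
Why: Silyl triflate etherification at low temperature takes the secondary C7 hydroxyl and leaves the tertiary C12 hydroxyl free for the later glycol cleavage.

Step 6
Reactants: 7 silyl ether dipivalate
Product: 8 triol (7R,8R,11S,12R)
Conditions: iBu2AlH (6 equiv), CH2Cl2, −78 °C; aq. potassium sodium tartrate work-up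
Reagents that add atoms: none
Why: Reductive ester cleavage with the aluminium hydride at −78 °C removes both pivalates without base and without reducing the dialkyl peroxide.

Step 7
Reactants: 8 triol
Product: 9 keto alcohol (7R,8R,11S)
Conditions: NaIO4, THF / NaH2PO4–Na2HPO4 buffer pH 7, 0 °C
Reagents that add atoms: none
Why: Malaprade glycol cleavage of the only vicinal diol (C12/C13) gives the C12 methyl ketone under neutral conditions and removes the auxiliary stereocentre C12.

Step 8
Reactants: 9 keto alcohol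
Product: 10 dioxanyl methyl ketone with C6 triethylsilyl ether (dioxane fragment)
Conditions: Et3SiCl, imidazole, CH2Cl2, −20 °C
Reagents that add atoms: chlorotriethylsilane, CC[Si](Cl)(CC)CC
Why: Silylation masks the primary alcohol, which would quench the ylide of step 19, as an ether that step 20 can later oxidise directly.

Step 9
Reactants: 11 ethyl acetoacetate
Product: 12 ethyl (2E)-3-{[(trifluoromethyl)sulfonyl]oxy}but-2-enoate
Conditions: Tf2O, aq. Me4NOH, hexanes, 5 °C → rt
Reagents that add atoms: trifluoromethanesulfonic anhydride, O=S(=O)(OS(=O)(=O)C(F)(F)F)C(F)(F)F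
Why: Stereoselective enol triflation, in which O-sulfonylation of the non-chelated tetramethylammonium enolate gives the (E)-enol triflate that will become the (3E) alkene.

Step 10
Reactants: 12 enol triflate ester
Product: 13 (2E)-4-hydroxybut-2-en-2-yl trifluoromethanesulfonate
Conditions: iBu2AlH (2.2 equiv), CH2Cl2, −78 °C
Reagents that add atoms: none
Why: 1,2-Reduction of the conjugated ester by the aluminium hydride at low temperature gives the allylic alcohol without touching the enol triflate.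

Step 11
Reactants: 13 allylic alcohol
Product: 14 (2E)-4-oxobut-2-en-2-yl trifluoromethanesulfonate
Conditions: Dess–Martin periodinane, NaHCO3, CH2Cl2, 0 °C
Reagents that add atoms: none
Why: Dess–Martin oxidation gives the enal under buffered, non-nucleophilic conditions that preserve the (E)-enol triflate.

Step 12
Reactants: 15 (2E)-penta-2,4-dien-1-ol
Product: 16 tert-butyl(dimethyl)[(2E)-penta-2,4-dien-1-yloxy]silane
Conditions: TBSCl, imidazole, DMF, 0 °C → rt
Reagents that add atoms: tert-butyldimethylsilyl chloride, CC(C)(C)[Si](C)(C)Cl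
Why: Routine silyl protection, since the free hydroxyl would consume the borane in the next step.

Step 13
Reactants: 16 dienyl silyl ether
Product: 17 (Z)-allylboronate
Conditions: pinacolborane, Ni(cod)2 (2.5 mol %), PCy3 (2.5 mol %), toluene, rt
Reagents that add atoms: pinacolborane, CC1(C)OBOC1(C)C
Why: Nickel-catalysed 1,4-hydroboration of the 1,3-diene places boron on the unsubstituted terminus and gives the (Z)-allylboronate needed for a syn-selective allylation.

Step 14
Reactants: 14 enal; 17 (Z)-allylboronate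
Product: 19 (2E,4R,5S)-5-[2-(tert-butyldimethylsilyloxy)ethyl]-4-hydroxyhepta-2,6-dien-2-yl trifluoromethanesulfonate, via pinacol borate 18 (not isolated)
Conditions: (R)-3,3'-bis(2,4,6-triisopropylphenyl)-1,1'-binaphthyl-2,2'-diyl hydrogen phosphate [(R)-TRIP] (5 mol %), 4 Å MS, toluene, −30 °C; aq. NaHCO3 work-up
Reagents that add atoms: none
Why: Chiral phosphoric acid-catalysed allylboration through a closed chair transition state, in which the (Z)-boronate geometry fixes the syn C1/C2 relationship and the catalyst selects the aldehyde face, setting C1 and C2 together.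

Step 15
Reactants: 19 homoallylic alcohol
Product: 21 (2E,4R,5R)-5-[2-(tert-butyldimethylsilyloxy)ethyl]-4,7-dihydroxyhept-2-en-2-yl trifluoromethanesulfonate, via bis-boryl adduct 20 (not isolated)
Conditions: 9-BBN-H (2.5 equiv), THF, rt; then aq. NaOH, 30 % H2O2, 0 °C
Reagents that add atoms: hydrogen peroxide, OO
Why: Anti-Markovnikov hydroboration–oxidation, in which the bulky borane attacks only the monosubstituted alkene and delivers the C16 primary alcohol without creating a stereocentre.

Step 16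
Reactants: 21 diol
Product: 23 cis-lactone (4S,5R)-4-[2-(tert-butyldimethylsilyloxy)ethyl]-5-[(1E)-2-(triflyloxy)prop-1-en-1-yl]oxolan-2-one, via lactol 22 (not isolated)
Conditions: (2,2,6,6-tetramethylpiperidin-1-yl)oxyl (TEMPO, 0.2 equiv), PhI(OAc)2 (2.5 equiv), CH2Cl2, rt
Reagents that add atoms: none
Why: Oxoammonium-mediated oxidative lactonisation, in which the primary alcohol is oxidised to the aldehyde, closes onto the C2 hydroxyl as the lactol and is oxidised on to the γ-lactone with C1 and C2 unchanged.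

Step 17
Reactants: 23 lactone silyl ether
Product: 24 (4R,5R)-4-(2-bromoethyl)-5-[(1E)-2-(triflyloxy)prop-1-en-1-yl]oxolan-2-one
Conditions: Ph3PBr2, CH2Cl2, 0 °C → rt
Reagents that add atoms: dibromotriphenylphosphorane, BrP(Br)(c1ccccc1)(c1ccccc1)c1ccccc1
Why: Direct conversion of the primary silyl ether into the bromide through an alkoxyphosphonium intermediate (Appel-type SN2 at C13), with lactone and enol triflate inert.

Step 18
Reactants: 24 bromide
Product: 25 {2-[(2R,3R)-5-oxo-2-((1E)-2-(triflyloxy)prop-1-en-1-yl)oxolan-3-yl]ethyl}triphenylphosphonium bromide (lactone fragment)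
Conditions: PPh3, MeCN, 80 °C
Reagents that add atoms: triphenylphosphine, c1ccc(cc1)P(c1ccccc1)c1ccccc1
Why: SN2 quaternisation of the primary bromide gives the Wittig salt.

Step 19
Reactants: 25 phosphonium bromide; 10 dioxanyl methyl ketone
Product: 27 seco lactone with (12Z)-alkene (1S,2R,3E,7R,8R,11S,12Z), via ylide 26 (not isolated)
Conditions: 25 (1.4 equiv), KN(SiMe3)2, THF, −78 °C; then 10, −78 → −20 °C
Reagents that add atoms: none
Why: Wittig olefination of an α-oxygenated methyl ketone with a salt-free non-stabilised ylide at low temperature (Still's Z-selective variant) places C14 cis to the oxygen-bearing C11, so the (12Z) geometry is set here.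

Step 20
Reactants: 27 seco lactone
Product: 28 C6 aldehyde
Conditions: (COCl)2, DMSO, CH2Cl2, −78 → −30 °C; then Et3N, → 0 °C
Reagents that add atoms: none
Why: Swern oxidation cleaves the primary triethylsilyl ether and oxidises it to the aldehyde in one operation, while the secondary tert-butyldimethylsilyl ether and the peroxide survive.

Step 21
Reactants: 28 aldehyde
Product: 29 seco compound with C5=C6 terminal alkene
Conditions: Ph3PCH3Br, KN(SiMe3)2, THF, 0 °C; then 28, −78 → 0 °C
Reagents that add atoms: methyltriphenylphosphonium bromide, C[P+](c1ccccc1)(c1ccccc1)c1ccccc1.[Br-]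
Why: Wittig methylenation of the α-silyloxy aldehyde introduces C5 and is far faster than attack on the lactone.

Step 22
Reactants: 29 seco alkene enol triflate
Product: 31 macrocyclic lactone (1S,2R,3E,7R,8R,11S,12Z)-7-(tert-butyldimethylsilyloxy)-8,11-epidioxycembra-3,12-dien-16,2-olide, via alkyl-9-BBN adduct 30 (not isolated)
Conditions: 9-BBN-H, THF, rt; then slow addition to PdCl2(dppf) (10 mol %), AsPh3, aq. K3PO4, THF/DMF, 50 °C, 1 mM
Reagents that add atoms: none
Why: B-alkyl Suzuki–Miyaura macrocyclisation, in which hydroboration of the only monosubstituted alkene and palladium-catalysed sp3–sp2 coupling with the enol triflate close the ring at C4–C5 with retention of the (3E) geometry and no new stereocentre.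

Step 23
Reactants: 31 macrocyclic lactone
Product: 34 α-methylene lactone (1S,2S,3E,7R,8R,11S,12Z)-7-(tert-butyldimethylsilyloxy)-8,11-epidioxycembra-3,12,15(17)-trien-16,2-olide, via Mannich base 32 (not isolated), via ammonium iodide 33 (not isolated)
Conditions: LiN(iPr)2, THF, −78 °C; CH2=NMe2+ I−, −78 °C → rt; MeI, MeOH; aq. NaHCO3, CH2Cl2
Reagents that add atoms: N,N-dimethylmethyleneiminium iodide (Eschenmoser's salt), C=[N+](C)C.[I-]
Why: Eschenmoser α-methylenation (Mannich reaction of the lithium lactone enolate, N-methylation, Hofmann-type elimination) installs C17, and the transient C15 stereocentre disappears on elimination.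

Step 24
Reactants: 34 silyl ether
Product: 35 C7 alcohol
Conditions: HF·pyridine, pyridine, THF, 0 °C → rt
Reagents that add atoms: none
Why: Buffered fluoride desilylation frees the hindered C7 hydroxyl without base, which spares the allylic peroxide and the α-methylene lactone.

Step 25
Reactants: 35 alcohol
Product: 36 target (1S,2S,3E,7R,8R,11S,12Z)-7-acetoxy-8,11-epidioxycembra-3,12,15(17)-trien-16,2-olide
Conditions: Ac2O, 4-(dimethylamino)pyridine, pyridine, CH2Cl2, rt
Reagents that add atoms: acetic anhydride, CC(=O)OC(C)=O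
Why: Nucleophile-catalysed acetylation of the secondary alcohol completes the target with retention at C7.

**Compound list**

1 | nerol, (2Z)-3,7-dimethylocta-2,6-dien-1-ol | CC(C)=CCC/C(C)=C\CO | starting material
2 | 8-hydroxynerol, (2E,6Z)-2,6-dimethylocta-2,6-diene-1,8-diol | OC/C=C(C)\CC/C=C(\C)CO | intermediate
3 | bis-epoxy diol (7R,8S,11R,12R), [(2R,3S)-3-{2-[(2R,3R)-3-(hydroxymethyl)-3-methyloxiran-2-yl]ethyl}-3-methyloxiran-2-yl]methanol | OC[C@H]1O[C@@]1(C)CC[C@H]1O[C@]1(C)CO | intermediate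
4 | dipivalate of 3 (7R,8S,11R,12R) | CC(C)(C)C(=O)OC[C@H]1O[C@@]1(C)CC[C@H]1O[C@]1(C)COC(=O)C(C)(C)C | intermediate
5 | hydroperoxy epoxide (7R,8R,11R,12R), (2R,3R)-3-hydroperoxy-2-hydroxy-3-methyl-5-{(2R,3R)-3-methyl-3-[(pivaloyloxy)methyl]oxiran-2-yl}pentyl pivalate (not isolated) | CC(C)(C)C(=O)OC[C@@H](O)[C@](C)(OO)CC[C@H]1O[C@]1(C)COC(=O)C(C)(C)C | intermediate
6 | dioxane diol dipivalate (7R,8R,11S,12R), (2R)-2-hydroxy-2-{(3S,6R)-6-[(1R)-1-hydroxy-2-(pivaloyloxy)ethyl]-6-methyl-1,2-dioxan-3-yl}propyl pivalate | CC(C)(C)C(=O)OC[C@@H](O)[C@@]1(C)CC[C@H](OO1)[C@](C)(O)COC(=O)C(C)(C)C | intermediate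
7 | C7 tert-butyldimethylsilyl ether of 6 (7R,8R,11S,12R) | CC(C)(C)C(=O)OC[C@@H](O[Si](C)(C)C(C)(C)C)[C@@]1(C)CC[C@H](OO1)[C@](C)(O)COC(=O)C(C)(C)C | intermediate
8 | triol (7R,8R,11S,12R), (2R)-2-{(3S,6R)-6-[(1R)-1-(tert-butyldimethylsilyloxy)-2-hydroxyethyl]-6-methyl-1,2-dioxan-3-yl}propane-1,2-diol | OC[C@@H](O[Si](C)(C)C(C)(C)C)[C@@]1(C)CC[C@H](OO1)[C@](C)(O)CO | intermediate
9 | keto alcohol (7R,8R,11S), 1-{(3S,6R)-6-[(1R)-1-(tert-butyldimethylsilyloxy)-2-hydroxyethyl]-6-methyl-1,2-dioxan-3-yl}ethan-1-one | OC[C@@H](O[Si](C)(C)C(C)(C)C)[C@@]1(C)CC[C@H](OO1)C(C)=O | intermediate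
10 | dioxane fragment (7R,8R,11S), C6 triethylsilyl ether of 9 | CC[Si](CC)(CC)OC[C@@H](O[Si](C)(C)C(C)(C)C)[C@@]1(C)CC[C@H](OO1)C(C)=O | intermediate
11 | ethyl acetoacetate (ethyl 3-oxobutanoate) | CCOC(=O)CC(C)=O | starting material
12 | ethyl (2E)-3-{[(trifluoromethyl)sulfonyl]oxy}but-2-enoate | CCOC(=O)/C=C(\C)OS(=O)(=O)C(F)(F)F | intermediate
13 | (2E)-4-hydroxybut-2-en-2-yl trifluoromethanesulfonate | OC/C=C(\C)OS(=O)(=O)C(F)(F)F | intermediate
14 | (2E)-4-oxobut-2-en-2-yl trifluoromethanesulfonate | O=C/C=C(\C)OS(=O)(=O)C(F)(F)F | intermediate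
15 | (2E)-penta-2,4-dien-1-ol | C=C/C=C/CO | starting material
16 | tert-butyl(dimethyl)[(2E)-penta-2,4-dien-1-yloxy]silane | C=C/C=C/CO[Si](C)(C)C(C)(C)C | intermediate
17 | (Z)-allylboronate, tert-butyl(dimethyl){[(3Z)-5-(4,4,5,5-tetramethyl-1,3,2-dioxaborolan-2-yl)pent-3-en-1-yl]oxy}silane | CC1(C)OB(C/C=C\CCO[Si](C)(C)C(C)(C)C)OC1(C)C | intermediate
18 | pinacol borate of 19 (1S,2R) (not isolated) | C=C[C@H](CCO[Si](C)(C)C(C)(C)C)[C@@H](OB1OC(C)(C)C(C)(C)O1)/C=C(\C)OS(=O)(=O)C(F)(F)F | intermediate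
19 | (2E,4R,5S)-5-[2-(tert-butyldimethylsilyloxy)ethyl]-4-hydroxyhepta-2,6-dien-2-yl trifluoromethanesulfonate (1S,2R) | C=C[C@H](CCO[Si](C)(C)C(C)(C)C)[C@@H](O)/C=C(\C)OS(=O)(=O)C(F)(F)F | intermediate
20 | bis-boryl adduct of 19: C16-(9-BBN) alkylborane with the C2 oxygen as 9-BBN borinate (not isolated) | B1(C2CCCC1CCC2)CC[C@H](CCO[Si](C)(C)C(C)(C)C)[C@@H](OB3C4CCCC3CCC4)/C=C(\C)OS(=O)(=O)C(F)(F)F | intermediate
21 | (2E,4R,5R)-5-[2-(tert-butyldimethylsilyloxy)ethyl]-4,7-dihydroxyhept-2-en-2-yl trifluoromethanesulfonate (1R,2R) | OCC[C@H](CCO[Si](C)(C)C(C)(C)C)[C@@H](O)/C=C(\C)OS(=O)(=O)C(F)(F)F | intermediate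
22 | lactol, (4S,5R)-4-[2-(tert-butyldimethylsilyloxy)ethyl]-5-[(1E)-2-(triflyloxy)prop-1-en-1-yl]oxolan-2-ol, anomer mixture (not isolated) | OC1C[C@H](CCO[Si](C)(C)C(C)(C)C)[C@H](/C=C(\C)OS(=O)(=O)C(F)(F)F)O1 | intermediate
23 | cis-lactone (4S,5R)-4-[2-(tert-butyldimethylsilyloxy)ethyl]-5-[(1E)-2-(triflyloxy)prop-1-en-1-yl]oxolan-2-one | O=C1C[C@H](CCO[Si](C)(C)C(C)(C)C)[C@H](/C=C(\C)OS(=O)(=O)C(F)(F)F)O1 | intermediate
24 | (4R,5R)-4-(2-bromoethyl)-5-[(1E)-2-(triflyloxy)prop-1-en-1-yl]oxolan-2-one | O=C1C[C@H](CCBr)[C@H](/C=C(\C)OS(=O)(=O)C(F)(F)F)O1 | intermediate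
25 | lactone fragment, {2-[(2R,3R)-5-oxo-2-((1E)-2-(triflyloxy)prop-1-en-1-yl)oxolan-3-yl]ethyl}triphenylphosphonium bromide | O=C1C[C@H](CC[P+](c2ccccc2)(c2ccccc2)c2ccccc2)[C@H](/C=C(\C)OS(=O)(=O)C(F)(F)F)O1.[Br-] | intermediate
26 | ylide of 25 (not isolated) | O=C1C[C@H](CC=P(c2ccccc2)(c2ccccc2)c2ccccc2)[C@H](/C=C(\C)OS(=O)(=O)C(F)(F)F)O1 | intermediate
27 | seco lactone (1S,2R,3E,7R,8R,11S,12Z): cis-lactone carrying the C3=C4 enol triflate and, through C14–C13=C12, the 8,11-epidioxide with C7 OTBS and C6 OSiEt3 | CC[Si](CC)(CC)OC[C@@H](O[Si](C)(C)C(C)(C)C)[C@@]1(C)CC[C@H](OO1)/C(C)=C\C[C@H]1CC(=O)O[C@H]1/C=C(\C)OS(=O)(=O)C(F)(F)F | intermediate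
28 | C6 aldehyde of 27 (1S,2R,3E,7S,8R,11S,12Z; the 7S label is a priority change only) | O=C[C@@H](O[Si](C)(C)C(C)(C)C)[C@@]1(C)CC[C@H](OO1)/C(C)=C\C[C@H]1CC(=O)O[C@H]1/C=C(\C)OS(=O)(=O)C(F)(F)F | intermediate
29 | seco compound with C5=C6 terminal alkene (1S,2R,3E,7R,8R,11S,12Z) | C=C[C@@H](O[Si](C)(C)C(C)(C)C)[C@@]1(C)CC[C@H](OO1)/C(C)=C\C[C@H]1CC(=O)O[C@H]1/C=C(\C)OS(=O)(=O)C(F)(F)F | intermediate
30 | C5 alkyl-9-BBN adduct of 29 (not isolated) | B1(C2CCCC1CCC2)CC[C@@H](O[Si](C)(C)C(C)(C)C)[C@@]3(C)CC[C@H](OO3)/C(C)=C\C[C@H]4CC(=O)O[C@H]4/C=C(\C)OS(=O)(=O)C(F)(F)F | intermediate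
31 | macrocyclic lactone (1S,2R,3E,7R,8R,11S,12Z)-7-(tert-butyldimethylsilyloxy)-8,11-epidioxycembra-3,12-dien-16,2-olide | C1C(=O)O[C@H]2/C=C(\C)CC[C@@H](O[Si](C)(C)C(C)(C)C)[C@@]3(C)CC[C@H](OO3)/C(C)=C\C[C@@H]12 | intermediate
32 | Mannich base, 15-[(dimethylamino)methyl] derivative of 31, C15 epimers (not isolated) | CN(C)CC1C(=O)O[C@H]2/C=C(\C)CC[C@@H](O[Si](C)(C)C(C)(C)C)[C@@]3(C)CC[C@H](OO3)/C(C)=C\C[C@@H]12 | intermediate
33 | trimethylammonium iodide of 32 (not isolated) | C[N+](C)(C)CC1C(=O)O[C@H]2/C=C(\C)CC[C@@H](O[Si](C)(C)C(C)(C)C)[C@@]3(C)CC[C@H](OO3)/C(C)=C\C[C@@H]12.[I-] | intermediate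
34 | (1S,2S,3E,7R,8R,11S,12Z)-7-(tert-butyldimethylsilyloxy)-8,11-epidioxycembra-3,12,15(17)-trien-16,2-olide | C=C1C(=O)O[C@H]2/C=C(\C)CC[C@@H](O[Si](C)(C)C(C)(C)C)[C@@]3(C)CC[C@H](OO3)/C(C)=C\C[C@@H]12 | intermediate
35 | (1S,2S,3E,7R,8R,11S,12Z)-7-hydroxy-8,11-epidioxycembra-3,12,15(17)-trien-16,2-olide | C=C1C(=O)O[C@H]2/C=C(\C)CC[C@@H](O)[C@@]3(C)CC[C@H](OO3)/C(C)=C\C[C@@H]12 | intermediate
36 | (1S,2S,3E,7R,8R,11S,12Z)-7-acetoxy-8,11-epidioxycembra-3,12,15(17)-trien-16,2-olide | C=C1C(=O)O[C@H]2/C=C(\C)CC[C@@H](OC(C)=O)[C@@]3(C)CC[C@H](OO3)/C(C)=C\C[C@@H]12 | target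

**Totals and risks**

Total step count: 25. Longest linear sequence: 15 steps (steps 1–8 then 19–25 from nerol; the same length from ethyl acetoacetate through steps 9–11, 14–18 and 19–25).

The step most likely to fail is step 19. The α-peroxy ketone 10 carries an acidic hydrogen at C11, and the basic ylide could trigger a Kornblum–DeLaMare fragmentation or simply enolise the methyl ketone. The fallback sets out from bromide 24 and ketone 10 and comes back at 27. 1-Phenyl-1H-tetrazole-5-thiol and K2CO3 in DMF convert 24 into the tetrazolyl sulfide F2. (NH4)6Mo7O24 and H2O2 in ethanol oxidise it to the tetrazolyl sulfone F3. The potassium salt of F3 (KN(SiMe3)2, THF, −78 °C) is a less basic carbanion and undergoes Julia–Kocienski olefination with 10. This route is not inherently Z-selective, so 27 is separated from its (12E) isomer on AgNO3-impregnated silica.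

Second is step 4. Hydrogen peroxide may open the deactivated 11,12-epoxide or the pivalate may take part, and in the ring closure the free C7 hydroxyl can compete with the hydroperoxide and give a tetrahydropyran. The fallback sets out from 4 and comes back at 7. After the perhydrolysis the crude hydroperoxy alcohol 5 is silylated on both oxygens (TBSOTf, 2,6-lutidine, −78 °C) to the bis-silyl derivative F1. One equivalent of Bu4NF at −40 °C cleaves only the labile peroxy–silyl bond. The peroxide anion so released opens the 11,12-epoxide at C11 while C7 stays silylated, which gives 7 directly and makes step 5 unnecessary.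

Third is step 22. Aqueous base at 50 °C may degrade the allylic peroxide, and intermolecular coupling competes with ring closure. The fallback sets out from 29 and comes back at 31. Stille coupling of the enol triflate with tributyl(vinyl)stannane (Pd(PPh3)4, LiCl, THF, 50 °C) gives the triene F4. Ring-closing metathesis of its two terminal alkenes with second-generation Grubbs catalyst (CH2Cl2, 40 °C, 1 mM) closes the ring at C5=C6 and gives the macrocyclic 3,5-diene F5. Diimide (potassium azodicarboxylate, AcOH, MeOH) then saturates only the disubstituted C5=C6 bond and leaves the trisubstituted alkenes and the O–O bond intact.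

Further compounds
F1 | step 4 | bis(tert-butyldimethylsilyl) derivative of 5 (C7 silyl ether, C8 silyl peroxide; 7R,8R,11R,12R) | CC(C)(C)C(=O)OC[C@@H](O[Si](C)(C)C(C)(C)C)[C@](C)(OO[Si](C)(C)C(C)(C)C)CC[C@H]1O[C@]1(C)COC(=O)C(C)(C)C
F2 | step 19 | (4R,5R)-4-{2-[(1-phenyl-1H-tetrazol-5-yl)sulfanyl]ethyl}-5-[(1E)-2-(triflyloxy)prop-1-en-1-yl]oxolan-2-one | O=C1C[C@H](CCSc2nnnn2-c2ccccc2)[C@H](/C=C(\C)OS(=O)(=O)C(F)(F)F)O1
F3 | step 19 | (4R,5R)-4-{2-[(1-phenyl-1H-tetrazol-5-yl)sulfonyl]ethyl}-5-[(1E)-2-(triflyloxy)prop-1-en-1-yl]oxolan-2-one | O=C1C[C@H](CCS(=O)(=O)c2nnnn2-c2ccccc2)[C@H](/C=C(\C)OS(=O)(=O)C(F)(F)F)O1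
F4 | step 22 | triene: 29 with the triflate replaced by a vinyl group at C4 | C=C[C@@H](O[Si](C)(C)C(C)(C)C)[C@@]1(C)CC[C@H](OO1)/C(C)=C\C[C@H]1CC(=O)O[C@H]1/C=C(\C)C=C
F5 | step 22 | macrocyclic 3,5-diene: 5,6-didehydro derivative of 31 (C5=C6 geometry not controlled) | C1C(=O)O[C@H]2/C=C(\C)C=C[C@@H](O[Si](C)(C)C(C)(C)C)[C@@]3(C)CC[C@H](OO3)/C(C)=C\C[C@@H]12
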